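**Assumption:** The target has no stereocentres and no E/Z-defined alkene (the prenyl terminus is gem-dimethyl), so it is achiral and "single enantiomer" needs no stereocontrol.

## Retrosynthetic overview

1. Both benzene rings are bought intact; no ring is formed. The only skeletal bonds made are the diaryl ether C–O and the aryl–prenyl C–C.
2. The ring-A phenols are unmasked last (two MOM ethers).
3. The prenyl group sits para to the free ring-B OH, whose two ortho positions are blocked, so it comes from an O-prenyl ether by para-Claisen–Cope rearrangement.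
4. The ring-B OH comes from an aryl aldehyde (Baeyer–Villiger/Dakin). That same aldehyde activates an ortho fluoride for SNAr, which forms the diaryl ether.
5. Fragments: methyl 2-hydroxy-4,6-bis(MOM-oxy)benzoate (from methyl 2,4,6-trihydroxybenzoate) and 2-fluoro-3,6-dimethoxybenzaldehyde (ortho-lithiation/formylation of 2-fluoro-1,4-dimethoxybenzene).

## Route

**Step 1**
Reactants: 1 methyl 2,4,6-trihydroxybenzoate; 2 chloromethyl methyl ether (MOMCl)
Product: 3 methyl 2-hydroxy-4,6-bis(methoxymethoxy)benzoate
Conditions: MOMCl (2.2 equiv), i-Pr2NEt, CH2Cl2, 0 °C → rt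
Reagents that add atoms: MOMCl, COCCl (two CH2OCH3 groups)
Why: Selective O-alkylation (Williamson type). The 4-OH and one ortho OH react, while the last ortho OH is strongly hydrogen-bonded to the ester carbonyl and stays free, as with 2,4,6-trihydroxyacetophenone.

**Step 2**
Reactants: 4 2-fluoro-1,4-dimethoxybenzene; 5 N,N-dimethylformamide
Product: 6 2-fluoro-3,6-dimethoxybenzaldehyde
Conditions: n-BuLi, THF, −78 °C, 1 h; DMF, −78 → 0 °C; aq NH4Cl
Reagents that add atoms: DMF, CN(C)C=O (the CHO group)
Why: Directed ortho-metalation at the C–H flanked by F and OMe (cooperative directors, most acidic site), then formylation. Holding at −78 °C prevents LiF loss to the aryne.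

**Step 3**
Reactants: 3 methyl 2-hydroxy-4,6-bis(methoxymethoxy)benzoate; 6 2-fluoro-3,6-dimethoxybenzaldehyde
Product: 7 methyl 2-(2-formyl-3,6-dimethoxyphenoxy)-4,6-bis(methoxymethoxy)benzoate
Conditions: Cs2CO3, dry DMF, 100–110 °C (6 in 1.2 equiv)
Reagents that add atoms: none (only 3 and 6; HF is lost)
Why: SNAr. The caesium phenoxide of 3 displaces fluoride ortho to the formyl group through a formyl-stabilised Meisenheimer complex. MOM ethers, the methyl ester and the non-enolisable aldehyde tolerate anhydrous carbonate.

**Step 4**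
Reactants: 7 methyl 2-(2-formyl-3,6-dimethoxyphenoxy)-4,6-bis(methoxymethoxy)benzoate; 8 mCPBA
Product: 9 methyl 2-(2-hydroxy-3,6-dimethoxyphenoxy)-4,6-bis(methoxymethoxy)benzoate
Conditions: mCPBA, NaHCO3, CH2Cl2, 0 °C → rt; Na2S2O3 quench; then K2CO3, MeOH, 0 °C, short
Reagents that add atoms: mCPBA, OOC(=O)c1cccc(Cl)c1 (one O; the formyl carbon leaves as formate)
Why: Baeyer–Villiger (Dakin-type) oxidation. The electron-rich di-ortho-oxygenated aryl migrates to give the aryl formate, which is methanolysed to the phenol. Bicarbonate buffering protects the MOM ethers, and the hindered benzoate is untouched in MeOH.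

**Step 5**
Reactants: 9 methyl 2-(2-hydroxy-3,6-dimethoxyphenoxy)-4,6-bis(methoxymethoxy)benzoate; 10 prenyl bromide (1-bromo-3-methylbut-2-ene)
Product: 11 methyl 2-[3,6-dimethoxy-2-(3-methylbut-2-enyloxy)phenoxy]-4,6-bis(methoxymethoxy)benzoate
Conditions: prenyl bromide, K2CO3, acetone, 50 °C
Reagents that add atoms: prenyl bromide, CC(C)=CCBr (C5H9)
Why: Williamson O-alkylation (SN2) of the only free phenol. Mild base avoids Smiles rearrangement or lactonisation onto the ester.

**Step 6**
Reactants: 11 methyl 2-[3,6-dimethoxy-2-(3-methylbut-2-enyloxy)phenoxy]-4,6-bis(methoxymethoxy)benzoate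
Product: 12 methyl 2-[2-hydroxy-3,6-dimethoxy-5-(3-methylbut-2-enyl)phenoxy]-4,6-bis(methoxymethoxy)benzoate
Conditions: PhNEt2, degassed, 200 °C, sealed tube, 1–3 h
Reagents that add atoms: none
Why: para-Claisen–Cope rearrangement. Both ortho positions (OAr, OMe) are blocked, so the [3,3] shift to an ortho dienone is followed by a Cope [3,3] shift to the free para carbon and tautomerisation. The double allylic inversion restores the linear prenyl group, and the process is intramolecular, so ring A is not touched.

**Step 7**
Reactants: 12 methyl 2-[2-hydroxy-3,6-dimethoxy-5-(3-methylbut-2-enyl)phenoxy]-4,6-bis(methoxymethoxy)benzoate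
Product: 13 methyl 2,4-dihydroxy-6-[2-hydroxy-3,6-dimethoxy-5-(3-methylbut-2-enyl)phenoxy]benzoate
Conditions: 3 M HCl in MeOH, rt → 40 °C
Reagents that add atoms: none
Why: Acid-catalysed acetal (MOM) methanolysis. The methyl ester is stable in MeOH, and the prenyl group has no ortho OH, so chroman formation is impossible.

## Compound list

1 | methyl 2,4,6-trihydroxybenzoate | COC(=O)c1c(O)cc(O)cc1O | starting material
2 | chloromethyl methyl ether (MOMCl) | COCCl | starting material (reagent)
3 | methyl 2-hydroxy-4,6-bis(methoxymethoxy)benzoate | COC(=O)c1c(O)cc(OCOC)cc1OCOC | intermediate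
4 | 2-fluoro-1,4-dimethoxybenzene | COc1ccc(OC)c(F)c1 | starting material
5 | N,N-dimethylformamide | CN(C)C=O | starting material (reagent)
6 | 2-fluoro-3,6-dimethoxybenzaldehyde | COc1ccc(OC)c(C=O)c1F | intermediate
7 | methyl 2-(2-formyl-3,6-dimethoxyphenoxy)-4,6-bis(methoxymethoxy)benzoate | COC(=O)c1c(OCOC)cc(OCOC)cc1Oc1c(C=O)c(OC)ccc1OC | intermediate
8 | meta-chloroperoxybenzoic acid (mCPBA) | OOC(=O)c1cccc(Cl)c1 | starting material (reagent)
9 | methyl 2-(2-hydroxy-3,6-dimethoxyphenoxy)-4,6-bis(methoxymethoxy)benzoate | COC(=O)c1c(OCOC)cc(OCOC)cc1Oc1c(O)c(OC)ccc1OC | intermediate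
10 | prenyl bromide (1-bromo-3-methylbut-2-ene) | CC(C)=CCBr | starting material
11 | methyl 2-[3,6-dimethoxy-2-(3-methylbut-2-enyloxy)phenoxy]-4,6-bis(methoxymethoxy)benzoate | COC(=O)c1c(OCOC)cc(OCOC)cc1Oc1c(OCC=C(C)C)c(OC)ccc1OC | intermediate
12 | methyl 2-[2-hydroxy-3,6-dimethoxy-5-(3-methylbut-2-enyl)phenoxy]-4,6-bis(methoxymethoxy)benzoate | COC(=O)c1c(OCOC)cc(OCOC)cc1Oc1c(O)c(OC)cc(CC=C(C)C)c1OC | intermediate
13 | methyl 2,4-dihydroxy-6-[2-hydroxy-3,6-dimethoxy-5-(3-methylbut-2-enyl)phenoxy]benzoate (achiral) | COC(=O)c1c(O)cc(O)cc1Oc1c(O)c(OC)cc(CC=C(C)C)c1OC | target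

## Summary

**Total steps:** 7. **Longest linear sequence:** 6 (steps 1, 3, 4, 5, 6, 7; or 2, 3–7).

**Steps most likely to fail, with fallbacks**

1. **Step 3 (SNAr).** The phenoxide is a weak, ester-conjugated nucleophile and the fluoride is hindered and activated only by one formyl group. Fallback: tether first. Mono-acylate symmetric 3,6-dimethoxycatechol with 2-bromo-4,6-bis(MOM-oxy)benzoyl chloride, close the depsidone by intramolecular Cu-catalysed Ullmann etherification, then open the lactone with NaOMe/MeOH. This gives compound 9 directly.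
2. **Step 6 (para-Claisen–Cope).** Thermal loss of isoprene back to phenol 9, or incomplete ortho-to-para migration, may lower the yield. Fallback: brominate 9 para to the free phenol (NBS) and install the prenyl group by Pd-catalysed Stille coupling with tributyl(prenyl)stannane.
3. **Step 7 (acidic MOM removal).** The trisubstituted alkene on an electron-rich arene may add HCl or MeOH before the para MOM ether is cleaved. Fallback: use allyl bromide in step 5 (the allyl para-Claisen is cleaner), remove the MOM groups with acid while the terminal allyl is inert, then form the prenyl group last by cross-metathesis with 2-methyl-2-butene (Grubbs II) on the free triphenol.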